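**Retrosynthetic overview**
- Feature: in ring C (the dihydropyranone) the tertiary carbinol C3, which carries ring B, sits between the C4 ketone and an unsubstituted O1–C2H2 unit. This is an isoflavone whose C2=C3 bond has taken up oxygen at C3 and hydrogen at C2.
- Target ⇐ MOM removal ⇐ reoxidation of C4 ⇐ hydride opening at C2 of a cis (2S,3R)-2,3-epoxide ⇐ asymmetric nucleophilic epoxidation of the flat, MOM-protected 6,8-diprenylisoflavone (C2–O and C3–O bonds, both stereocentres).
- Isoflavone ⇐ Suzuki–Miyaura coupling (C3–C1' bond) of a 3-iodochromone with the ring B pinacol boronate from 4-bromoresorcinol; iodochromone ⇐ enaminone/iodine closure of ring C on 3,5-diprenyl-2,4-dihydroxyacetophenone ⇐ 2',4'-dihydroxyacetophenone and two equivalents of prenyl bromide.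
- Ring order: rings A and B are bought as arenes; ring C is closed in step 4; the oxirane is closed in step 8 and opened again in step 9.

Key step: step 8

Remark: the pseudoenantiomer of the cinchona salt is chosen so that the (2S,3R)-epoxide is formed; this is to be confirmed on the substrate.

**Route**

Step 1
Reactants: 1 2',4'-dihydroxyacetophenone; 2 prenyl bromide
Product: 3 1-[2,4-dihydroxy-3,5-bis(3-methylbut-2-en-1-yl)phenyl]ethanone
Conditions: prenyl bromide (2.5 equiv in all), 10% aq KOH, 0 °C to rt
Reagents that add atoms: prenyl bromide (the second equivalent of 2, which supplies the second prenyl group), CC(C)=CCBr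
Why: In water the resacetophenone phenoxide is alkylated on carbon (C-alkylation of an ambident phenoxide), and C3 and C5 are the only ring positions ortho or para to both oxygens, so two equivalents of prenyl bromide should be taken up, one at each of these carbons, with mono-C- and O-alkylated by-products removed by chromatography.

Step 2
Reactants: 3 1-[2,4-dihydroxy-3,5-bis(3-methylbut-2-en-1-yl)phenyl]ethanone
Product: 4 1-[2-hydroxy-4-(methoxymethoxy)-3,5-bis(3-methylbut-2-en-1-yl)phenyl]ethanone
Conditions: MOMCl (1.2 equiv), K2CO3, acetone, 0 °C to rt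
Reagents that add atoms: chloromethyl methyl ether (MOMCl), COCCl
Why: The 2-hydroxyl is locked in a hydrogen bond to the ketone, so Williamson-type alkylation with a weak base should take only the more acidic 4-hydroxyl.

Step 3
Reactants: 4 1-[2-hydroxy-4-(methoxymethoxy)-3,5-bis(3-methylbut-2-en-1-yl)phenyl]ethanone
Product: 5 (E)-3-(dimethylamino)-1-[2-hydroxy-4-(methoxymethoxy)-3,5-bis(3-methylbut-2-en-1-yl)phenyl]prop-2-en-1-one
Conditions: Me2NCH(OMe)2 (3 equiv), toluene, 95 °C
Reagents that add atoms: N,N-dimethylformamide dimethyl acetal, COC(OC)N(C)C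
Why: Condensation of the methyl ketone with the formamide acetal gives the vinylogous amide (enaminone formation), and the chelated phenol stays free for the later ring closure.

Step 4
Reactants: 5 (E)-3-(dimethylamino)-1-[2-hydroxy-4-(methoxymethoxy)-3,5-bis(3-methylbut-2-en-1-yl)phenyl]prop-2-en-1-one
Product: 7 3-iodo-7-(methoxymethoxy)-6,8-bis(3-methylbut-2-en-1-yl)-4H-chromen-4-one, via 2-dimethylamino-3-iodochromanone 6 (not isolated)
Conditions: I2 (1.1 equiv), pyridine (1.2 equiv), CHCl3, 0 °C to rt; aq Na2S2O3/NaHCO3 wash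
Reagents that add atoms: iodine, [I][I]
Why: Iodine attacks the electron-rich α-carbon of the enaminone far faster than the prenyl alkenes, the phenol adds to the iminium carbon in a 6-endo closure of ring C and dimethylamine is lost (iodine-mediated enaminone cyclisation to a 3-iodochromone), while one equivalent of iodine, the pyridine buffer and the MOM cap on O7 keep the prenyl groups out of iodoetherification.

Step 5
Reactants: 8 4-bromoresorcinol
Product: 9 1-bromo-2,4-bis(methoxymethoxy)benzene
Conditions: NaH (2.4 equiv), MOMCl (2.4 equiv), DMF, 0 °C to rt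
Reagents that add atoms: chloromethyl methyl ether (MOMCl, first equivalent), COCCl; chloromethyl methyl ether (MOMCl, second equivalent), COCCl
Why: Both phenoxides are alkylated by MOMCl (Williamson etherification), giving base-stable acetals that tolerate the two palladium steps and the alkaline epoxidation.

Step 6
Reactants: 9 1-bromo-2,4-bis(methoxymethoxy)benzene
Product: 10 2-[2,4-bis(methoxymethoxy)phenyl]-4,4,5,5-tetramethyl-1,3,2-dioxaborolane
Conditions: B2pin2 (1.2 equiv), PdCl2(dppf) (3 mol%), KOAc (3 equiv), 1,4-dioxane, 90 °C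
Reagents that add atoms: bis(pinacolato)diboron, CC1(C)OB(OC1(C)C)B1OC(C)(C)C(C)(C)O1
Why: Miyaura borylation converts the aryl bromide into the pinacol boronate without an organolithium or an acidic work-up that would endanger the MOM ethers.

Step 7
Reactants: 7 3-iodo-7-(methoxymethoxy)-6,8-bis(3-methylbut-2-en-1-yl)-4H-chromen-4-one; 10 2-[2,4-bis(methoxymethoxy)phenyl]-4,4,5,5-tetramethyl-1,3,2-dioxaborolane
Product: 11 3-[2,4-bis(methoxymethoxy)phenyl]-7-(methoxymethoxy)-6,8-bis(3-methylbut-2-en-1-yl)-4H-chromen-4-one
Conditions: PdCl2(dppf) (5 mol%), K2CO3 (3 equiv), 1,4-dioxane/H2O, 80 °C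
Reagents that add atoms: none
Why: Suzuki–Miyaura coupling of the vinylic C3–I bond with the ortho-alkoxyaryl boronate forms the C3–C1' bond, and the trisubstituted prenyl alkenes do not enter Heck chemistry under these conditions.

Step 8
Reactants: 11 3-[2,4-bis(methoxymethoxy)phenyl]-7-(methoxymethoxy)-6,8-bis(3-methylbut-2-en-1-yl)-4H-chromen-4-one
Product: 13 (2S,3R)-2,3-epoxide of 11 [(1aS,7aR)-7a-[2,4-bis(methoxymethoxy)phenyl]-4-(methoxymethoxy)-3,5-bis(3-methylbut-2-en-1-yl)-1a,7a-dihydro-7H-oxireno[2,3-b]chromen-7-one], via C2 cumylperoxy enolate 12 (not isolated)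
Conditions: cumene hydroperoxide (2 equiv), N-[4-(trifluoromethyl)benzyl]cinchoninium or -cinchonidinium bromide (10 mol%, pseudoenantiomer as required for 13), 1 M aq KOH (0.5 equiv), toluene, 0 °C
Reagents that add atoms: cumene hydroperoxide, CC(C)(OO)c1ccccc1
Why: The cumylperoxide anion, drawn into toluene as an ion pair with the chiral ammonium cation, adds in a conjugate sense to C2 of the chromone enone to give the C4 enolate 12, and C3 of this enolate then attacks the proximal peroxide oxygen with loss of cumyl oxide, which forms the C2–O and C3–O bonds of the oxirane. The closest known reaction type is the asymmetric Weitz–Scheffer epoxidation of isoflavones and other enones with a hydroperoxide under cinchona phase-transfer catalysis. The oxirane closes in a 3-exo-tet mode and, being fused to the six-membered ring C, can only be cis, so C2 and C3 are set as one pair. The absolute sense, C3 R and with it C2 S, is controlled by the cation, whose free C9 hydroxyl binds the enolate oxygen and whose benzylated quinuclidinium face shields one side of the C2=C3 bond. The step needs chemoselectivity for the enone over the two prenyl alkenes and for peroxide over hydroxide at C2: the nucleophilic oxidant does not touch electron-rich alkenes, the lipophilic peroxide anion is extracted in preference to hydroxide so that ring C is not opened, and the three MOM ethers prevent phenoxide formation that would switch off the enone.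

Step 9
Reactants: 13 (2S,3R)-2,3-epoxide of 11
Product: 15 (3R)-3-[2,4-bis(methoxymethoxy)phenyl]-7-(methoxymethoxy)-6,8-bis(3-methylbut-2-en-1-yl)chromane-3,4-diol (C4 epimers), via C4 epoxy alcohol 14 (not isolated)
Conditions: LiBHEt3 (3 equiv), THF, −78 to 0 °C; then H2O
Reagents that add atoms: none
Why: LiBHEt3 first reduces the C4 ketone (1,2-reduction) and then opens the oxirane by SN2 attack of hydride at C2, the only oxirane carbon that is unhindered and acetal-like (C3 is quaternary), as in the hydride opening of glycal-type epoxides, so the C3–O bond and the C3 configuration are untouched; a nucleophilic, non-Lewis-acidic hydride is taken so that the C3–O bond benzylic to the electron-rich ring B is not ionised, and the C4 configuration is irrelevant because C4 is reoxidised.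

Step 10
Reactants: 15 (3R)-3-[2,4-bis(methoxymethoxy)phenyl]-7-(methoxymethoxy)-6,8-bis(3-methylbut-2-en-1-yl)chromane-3,4-diol
Product: 16 (3R)-3-[2,4-bis(methoxymethoxy)phenyl]-3-hydroxy-7-(methoxymethoxy)-6,8-bis(3-methylbut-2-en-1-yl)chroman-4-one
Conditions: IBX (1.5 equiv), DMSO, rt
Reagents that add atoms: none
Why: IBX oxidises the secondary benzylic C4 alcohol of the 1,2-diol to the ketone without cleaving the C3–C4 bond (hypervalent iodine oxidation), and the tertiary C3 alcohol, the MOM acetals and the prenyl alkenes are inert to it at room temperature.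

Step 11
Reactants: 16 (3R)-3-[2,4-bis(methoxymethoxy)phenyl]-3-hydroxy-7-(methoxymethoxy)-6,8-bis(3-methylbut-2-en-1-yl)chroman-4-one
Product: 17 (3R)-3-(2,4-dihydroxyphenyl)-3,7-dihydroxy-6,8-bis(3-methylbut-2-en-1-yl)chroman-4-one (CNP0211715.1)
Conditions: 3 M aq HCl, MeOH, 40 °C
Reagents that add atoms: none
Why: Acid-catalysed acetal exchange with methanol removes the three aryl MOM groups as dimethoxymethane, and dilute acid at mild temperature is used so that the freed C7 phenol does not add to its ortho prenyl alkenes, while the tertiary α-ketol at C3 has no α-hydrogen through which to enolise and its ionisation is disfavoured by the adjacent carbonyl, so it should keep its configuration.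

**Compound list**

1 | 2',4'-dihydroxyacetophenone [1-(2,4-dihydroxyphenyl)ethanone] | CC(=O)c1ccc(O)cc1O | starting material
2 | prenyl bromide (1-bromo-3-methylbut-2-ene) | CC(C)=CCBr | starting material
3 | 1-[2,4-dihydroxy-3,5-bis(3-methylbut-2-en-1-yl)phenyl]ethanone | CC(=O)c1cc(CC=C(C)C)c(O)c(CC=C(C)C)c1O | intermediate
4 | 1-[2-hydroxy-4-(methoxymethoxy)-3,5-bis(3-methylbut-2-en-1-yl)phenyl]ethanone | CC(=O)c1cc(CC=C(C)C)c(OCOC)c(CC=C(C)C)c1O | intermediate
5 | (E)-3-(dimethylamino)-1-[2-hydroxy-4-(methoxymethoxy)-3,5-bis(3-methylbut-2-en-1-yl)phenyl]prop-2-en-1-one | CN(C)/C=C/C(=O)c1cc(CC=C(C)C)c(OCOC)c(CC=C(C)C)c1O | intermediate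
6 | 2-(dimethylamino)-3-iodo-7-(methoxymethoxy)-6,8-bis(3-methylbut-2-en-1-yl)chroman-4-one (configuration of no consequence) | CC(C)=CCc1cc2c(c(CC=C(C)C)c1OCOC)OC(N(C)C)C(I)C2=O | intermediate (not isolated)
7 | 3-iodo-7-(methoxymethoxy)-6,8-bis(3-methylbut-2-en-1-yl)-4H-chromen-4-one | CC(C)=CCc1cc2c(c(CC=C(C)C)c1OCOC)OC=C(I)C2=O | intermediate
8 | 4-bromoresorcinol (4-bromobenzene-1,3-diol) | Oc1ccc(Br)c(O)c1 | starting material
9 | 1-bromo-2,4-bis(methoxymethoxy)benzene | COCOc1ccc(Br)c(OCOC)c1 | intermediate
10 | 2-[2,4-bis(methoxymethoxy)phenyl]-4,4,5,5-tetramethyl-1,3,2-dioxaborolane | COCOc1ccc(B2OC(C)(C)C(C)(C)O2)c(OCOC)c1 | intermediate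
11 | 3-[2,4-bis(methoxymethoxy)phenyl]-7-(methoxymethoxy)-6,8-bis(3-methylbut-2-en-1-yl)-4H-chromen-4-one (MOM-protected 6,8-diprenylisoflavone) | CC(C)=CCc1cc2c(c(CC=C(C)C)c1OCOC)OC=C(c1ccc(OCOC)cc1OCOC)C2=O | intermediate
12 | (2S)-2-(2-phenylpropan-2-ylperoxy) C4-enolate of 11 (ion pair with the ammonium cation) | CC(C)=CCc1cc2c(c(CC=C(C)C)c1OCOC)O[C@@H](OOC(C)(C)c1ccccc1)C(c1ccc(OCOC)cc1OCOC)=C2[O-] | intermediate (not isolated)
13 | (2S,3R)-2,3-epoxide of 11, cis-fused [(1aS,7aR)-7a-[2,4-bis(methoxymethoxy)phenyl]-4-(methoxymethoxy)-3,5-bis(3-methylbut-2-en-1-yl)-1a,7a-dihydro-7H-oxireno[2,3-b]chromen-7-one] | CC(C)=CCc1cc2c(c(CC=C(C)C)c1OCOC)O[C@H]1O[C@@]1(c1ccc(OCOC)cc1OCOC)C2=O | intermediate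
14 | C4 alcohol of epoxide 13, oxirane configuration unchanged, C4 epimers (present as its lithium alkoxide) | CC(C)=CCc1cc2c(c(CC=C(C)C)c1OCOC)O[C@H]1O[C@@]1(c1ccc(OCOC)cc1OCOC)C2O | intermediate (not isolated)
15 | (3R)-3-[2,4-bis(methoxymethoxy)phenyl]-7-(methoxymethoxy)-6,8-bis(3-methylbut-2-en-1-yl)chromane-3,4-diol, C4 epimers | CC(C)=CCc1cc2c(c(CC=C(C)C)c1OCOC)OC[C@](O)(c1ccc(OCOC)cc1OCOC)C2O | intermediate
16 | (3R)-3-[2,4-bis(methoxymethoxy)phenyl]-3-hydroxy-7-(methoxymethoxy)-6,8-bis(3-methylbut-2-en-1-yl)chroman-4-one | CC(C)=CCc1cc2c(c(CC=C(C)C)c1OCOC)OC[C@](O)(c1ccc(OCOC)cc1OCOC)C2=O | intermediate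
17 | (3R)-3-(2,4-dihydroxyphenyl)-3,7-dihydroxy-6,8-bis(3-methylbut-2-en-1-yl)chroman-4-one | CC(C)=CCc1cc2c(c(CC=C(C)C)c1O)OC[C@](O)(c1ccc(O)cc1O)C2=O | target

**Step count and risks**

Total steps: 11. Longest linear sequence: 9 steps (steps 1–4 and 7–11); steps 5 and 6 form the ring B branch.

Steps most likely to fail:

Step 8. The ammonium cation may discriminate poorly between the two faces of an isoflavone that carries an ortho-substituted ring B, or hydroxide may add at C2 and open ring C before the peroxide reacts. The fallback sets out from 11. Conjugate reduction with LiBH(s-Bu)3 in THF at −78 °C should give the racemic isoflavanone 3-[2,4-bis(methoxymethoxy)phenyl]-7-(methoxymethoxy)-6,8-bis(3-methylbut-2-en-1-yl)chroman-4-one F3. Its potassium enolate (KN(SiMe3)2, THF, −78 °C) would then be hydroxylated at C3 with one enantiomer of a camphor-derived N-sulfonyloxaziridine (asymmetric enolate oxidation), the reagent enantiomer being chosen for the 3R product. This rejoins the route at 16 and makes steps 9 and 10 unnecessary.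

Step 9. Hydride may be delivered to the wrong oxirane carbon, the C3–O bond may cleave, or the C4 alkoxide may attack the oxirane (Payne-type migration) and open ring C. The fallback sets out from 13 and keeps the ketone throughout. Thiophenol with Et3N in THF at 0 °C should open the oxirane at C2, the β-carbon of the epoxy ketone (C3 being quaternary), by anti attack to give (2R,3S)-3-[2,4-bis(methoxymethoxy)phenyl]-3-hydroxy-7-(methoxymethoxy)-6,8-bis(3-methylbut-2-en-1-yl)-2-(phenylsulfanyl)chroman-4-one F4, in which the sulfanyl group is trans to the 3-hydroxyl and the C3 oxygen sits as in 13. Bu3SnH with AIBN in toluene at 90 °C would then replace the C2–S bond by C–H through the α-oxy radical. This returns to the route at 16 and skips step 10.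

Step 1. O-alkylation, arrest at the mono-prenyl stage and geminal dialkylation at C3 all compete with the double C-prenylation. The fallback sets out from 1. Iodination with I2/HIO3 in aqueous ethanol should give 1-(2,4-dihydroxy-3,5-diiodophenyl)ethanone F1. MOMCl/K2CO3 in acetone would cap the 4-hydroxyl to give 1-[2-hydroxy-3,5-diiodo-4-(methoxymethoxy)phenyl]ethanone F2. A double Stille coupling with tributyl(3-methylbut-2-en-1-yl)stannane (Pd(PPh3)4, DMF, 95 °C) would then give 4, where the route is rejoined.

**Further compounds**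

F1 | step 1 | 1-(2,4-dihydroxy-3,5-diiodophenyl)ethanone | CC(=O)c1cc(I)c(O)c(I)c1O
F2 | step 1 | 1-[2-hydroxy-3,5-diiodo-4-(methoxymethoxy)phenyl]ethanone | CC(=O)c1cc(I)c(OCOC)c(I)c1O
F3 | step 8 | racemic 3-[2,4-bis(methoxymethoxy)phenyl]-7-(methoxymethoxy)-6,8-bis(3-methylbut-2-en-1-yl)chroman-4-one | CC(C)=CCc1cc2c(c(CC=C(C)C)c1OCOC)OCC(c1ccc(OCOC)cc1OCOC)C2=O
F4 | step 9 | (2R,3S)-3-[2,4-bis(methoxymethoxy)phenyl]-3-hydroxy-7-(methoxymethoxy)-6,8-bis(3-methylbut-2-en-1-yl)-2-(phenylsulfanyl)chroman-4-one (sulfanyl trans to 3-hydroxyl) | CC(C)=CCc1cc2c(c(CC=C(C)C)c1OCOC)O[C@H](Sc1ccccc1)[C@](O)(c1ccc(OCOC)cc1OCOC)C2=O
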